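(The runs come from a simulation on assumed constants; the scatter is artificial.)

| flask | substrate | partner | remark | time |
|---|---|---|---|---|
| south-west | 0.050 M | 0.090 M | run made earlier |  |
| south | 0.025 M | 0.090 M | run made earlier |  |
| west | 0.038 M | 0.090 M | run made earlier |  |
| noon | 0.050 M | 0.0900 M | a single well-mixed tank run continuously and read at steady state, 120 h in it on average |  |
| dawn | 0.050 M | 0.0900 M | a closed flask charged with all of it at once and left for 12 h | 12 h |
| winter | 0.050 M (fed, over 9.60 h) | 0.0900 M | a stirred flask in which substrate is dosed at a steady rate over 9.60 h without added volume, worked up at 12 h | 12 h |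
| dusk | 0.050 M | 0.0900 M | a single well-mixed tank run continuously and read at steady state, 12 h in it on average |  |

| run | time / h | target / % | side product / % | over-reaction product / % |
|---|---|---|---|---|
| south-west | 0.500 | 1.0 | 0 | 0.2 |
| south-west | 1.00 | 1.1 | 0.1 | 0 |
| south-west | 1.50 | 1.6 | 0.1 | 0 |
| south-west | 2.50 | 3.3 | 0.5 | 0.1 |
| south-west | 4.00 | 5.5 | 1.5 | 0.1 |
| south-west | 8.00 | 10.2 | 3.5 | 2.2 |
| south | 1.00 | 0.9 | 0 | 0.2 |
| south | 1.50 | 1.7 | 0.4 | 0 |
| south | 2.50 | 3.9 | 0.3 | 0.2 |
| south | 4.00 | 7.0 | 1.2 | 0.7 |
| south | 8.00 | 12.6 | 3.4 | 3.3 |
| south | 12.0 | 15.2 | 6.0 | 7.3 |
| west | 2.00 | 2.6 | 0.7 | 0.6 |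
| west | 4.00 | 6.3 | 1.3 | 0.7 |
| west | 6.00 | 9.2 | 2.1 | 2.0 |
| west | 8.00 | 11.3 | 2.8 | 3.3 |
| west | 10.0 | 13.0 | 4.3 | 4.6 |
| west | 12.0 | 13.5 | 5.3 | 6.1 |

(scatter of a reading: 0.3 percentage points)

- the stated concentrations are those of everything mixed, before any reaction; amounts are the same in each set-up
- the numbers in the tables scatter by 0.3 percentage points (one standard deviation)
- what may be going on: substrate <-> intermediate A; substrate + partner <-> intermediate B; partner + intermediate B -> target; intermediate A -> side product; intermediate B -> decomposed reagent; partner + target -> over-reaction product
- the feed brings no volume worth counting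
- the earlier runs were made in a closed, stirred flask

- the set-up with the highest share of target in all that became target or side product or over-reaction product, at the outlet or at the end ("none" if the first two lie within 2 percentage points) (noon / dawn / winter / dusk / none)
- share of target in all that became target or side product or over-reaction product, at the outlet or at the end, noon
- share of target in all that became target or side product or over-reaction product, at the outlet or at the end, dawn
- share of target in all that became target or side product or over-reaction product, at the outlet or at the end, winter
- share of target in all that became target or side product or over-reaction product, at the outlet or at the end, dusk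

After 12.0 h the west flask holds 6.1% of over-reaction product beside 13.5% of target, so I ask first how long target lasts there. I take target as building at a steady rate, though the west readings bend towards the end, which makes it on average about half the run old, and over-reaction product per target is then that age divided by a lifetime. This gives 13.3 h as the target's lifetime against over-reaction, a pseudo-first-order reading from the west flask that carries the scatter of its readings.

Next I ask how many lifetimes old the target is in each set-up. In dawn its age is half of 12 h, a count of 0.452. In winter the average dosed portion stays 7.20 h, and its target is half that old, 3.60 h, a count of 0.271. I take target leaving a tank as having stayed the mean time on average, so dusk, with the same figure as dawn's 12 h, counts 0.904, and noon counts 9.04 if the lifetime stays as read. Winter has the lowest count, so I commit to winter, then dawn, dusk and noon, with side product left uncounted.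

The forecast also reasons from age, “Share depends mostly on age”, and names winter: noon 12%, dawn 54%, winter 63%, dusk 46%.

The flasks give noon 7.78%, dawn 53.7%, winter 62.5% and dusk 40.8%, so winter is best, and the forecast for dusk stands 5.2 percentage points too high.

    substrate ⇌ intermediate A (K = 0.852, k = 0.0457 h⁻¹)
    substrate + partner ⇌ intermediate B (K = 14.1 L mol⁻¹, k = 3.69 L mol⁻¹ h⁻¹)
    partner + intermediate B → target (k = 0.872 L mol⁻¹ h⁻¹)
    intermediate A → side product (k = 0.0498 h⁻¹)
    intermediate B → decomposed reagent (k = 0.0318 h⁻¹)
    partner + target → over-reaction product (k = 0.951 L mol⁻¹ h⁻¹)

In winter, over-reaction product per target is 0.295 at 12.0 h, against my count of 0.271. For the same flask with 0.22 M of partner I shorten the lifetime in proportion to the partner charged, to 5.43 h, so the age of 3.60 h counts 0.663. That neighbour holds 18.8% of over-reaction product beside 20.7% of target, which is 0.909 per target, more than the count. Its share of target is 50.2%, against 62.5% in winter.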